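**Retrosynthetic overview**

1. Feature: in the oxolan-2-one ring (O1–C2–C3–C4–C5) the tertiary carbinol C3, which carries the OH and the 4-hydroxy-3-methoxybenzyl group, is bonded directly to the lactone carbonyl C2. This tertiary α-hydroxy ester is the product pattern of an α-ketol (benzilic-ester-type) 1,2-shift, and C4 is the enolisable α-carbon of a ketone before the shift.
2. Target 17 ⇐ bis(benzyl ether) 16 by hydrogenolysis.
3. 16 ⇐ racemic 5-hydroxy-2,3-diketone 14: hemiketalisation (O1–C2 bond, the only ring of the route) and shift of the benzyl group from C2 to C3 under a chiral Lewis acid, dynamic at C4 and at the hemiketal carbon.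
4. 14 ⇐ acyl dithiane 13 (unmasking) ⇐ ketone 12 + formaldehyde (C4–C5 bond) ⇐ lithiated 2-benzyl-1,3-dithiane 6 + N-methoxy-N-methyl amide 11 (C2–C3 bond).
5. 6 ⇐ 1,3-dithiane + the benzylic bromide from vanillin; 11 ⇐ syringaldehyde by olefination and hydrogenation.

Key step: step 11

Remark 1: diketone 14 is expected to exist as an equilibrating mixture of open chain, benzylic enol and cyclic hemiketal 15; it is named and counted as the open form, and 15 is listed as the intermediate of step 11.
Remark 2: the sense of induction of the ligand in step 11 cannot be predicted for a new reaction; the antipode that leads to (3S,4S)-16 is assigned by a first run.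

**Route**

Step 1
Reactants: 1 vanillin
Product: 2 4-(benzyloxy)-3-methoxybenzaldehyde
Conditions: BnBr, K2CO3, DMF, rt
Reagents that add atoms: benzyl bromide, BrCc1ccccc1
Why: Williamson ether synthesis on the phenoxide; the aldehyde does not react under these conditions.

Step 2
Reactants: 2 4-(benzyloxy)-3-methoxybenzaldehyde
Product: 3 [4-(benzyloxy)-3-methoxyphenyl]methanol
Conditions: NaBH4, MeOH/THF, 0 °C
Reagents that add atoms: none
Why: Borohydride reduction of an aryl aldehyde; the ethers are inert.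

Step 3
Reactants: 3 [4-(benzyloxy)-3-methoxyphenyl]methanol
Product: 4 1-(benzyloxy)-4-(bromomethyl)-2-methoxybenzene
Conditions: PBr3, Et2O, 0 °C; used without storage
Reagents that add atoms: phosphorus tribromide, BrP(Br)Br
Why: Bromination of an electron-rich benzylic alcohol through its phosphite ester; the aryl ethers survive the short, cold exposure.

Step 4
Reactants: 5 1,3-dithiane; 4 1-(benzyloxy)-4-(bromomethyl)-2-methoxybenzene
Product: 6 2-[4-(benzyloxy)-3-methoxybenzyl]-1,3-dithiane
Conditions: n-BuLi, THF, −30 °C; then 4, −78 → 0 °C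
Reagents that add atoms: none
Why: Corey–Seebach alkylation of 2-lithio-1,3-dithiane with a reactive benzylic bromide; the base is consumed before the benzyl ether is added.

Step 5
Reactants: 7 syringaldehyde
Product: 8 4-(benzyloxy)-3,5-dimethoxybenzaldehyde
Conditions: BnBr, K2CO3, DMF, 60 °C
Reagents that add atoms: benzyl bromide, BrCc1ccccc1
Why: Williamson ether synthesis; the flanked phenoxide needs gentle warming.

Step 6
Reactants: 8 4-(benzyloxy)-3,5-dimethoxybenzaldehyde; 9 diethyl {2-[methoxy(methyl)amino]-2-oxoethyl}phosphonate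
Product: 10 (2E)-3-[4-(benzyloxy)-3,5-dimethoxyphenyl]-N-methoxy-N-methylprop-2-enamide
Conditions: NaH, THF, 0 °C → rt
Reagents that add atoms: none
Why: Horner–Wadsworth–Emmons olefination with a stabilised phosphonate anion gives the E-enamide; the geometry is lost in the next step.

Step 7
Reactants: 10 (2E)-3-[4-(benzyloxy)-3,5-dimethoxyphenyl]-N-methoxy-N-methylprop-2-enamide
Product: 11 3-[4-(benzyloxy)-3,5-dimethoxyphenyl]-N-methoxy-N-methylpropanamide
Conditions: H2 (4 bar), RhCl(PPh3)3 (5 mol %), toluene/EtOH 1:1, 50 °C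
Reagents that add atoms: none
Why: Homogeneous Rh(I) hydrogenation saturates the disubstituted conjugated C=C and does not hydrogenolyse the aryl benzyl ether or the N–O bond.

Step 8
Reactants: 6 2-[4-(benzyloxy)-3-methoxybenzyl]-1,3-dithiane; 11 3-[4-(benzyloxy)-3,5-dimethoxyphenyl]-N-methoxy-N-methylpropanamide
Product: 12 1-{2-[4-(benzyloxy)-3-methoxybenzyl]-1,3-dithian-2-yl}-3-[4-(benzyloxy)-3,5-dimethoxyphenyl]propan-1-one
Conditions: 6, n-BuLi, THF, −30 °C; then 11, −78 → 0 °C; AcOH quench
Reagents that add atoms: none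
Why: Corey–Seebach acylation; the chelated tetrahedral adduct of the N-methoxy-N-methyl amide blocks a second addition and collapses to the ketone on quench.

Step 9
Reactants: 12 1-{2-[4-(benzyloxy)-3-methoxybenzyl]-1,3-dithian-2-yl}-3-[4-(benzyloxy)-3,5-dimethoxyphenyl]propan-1-one
Product: 13 rac-1-{2-[4-(benzyloxy)-3-methoxybenzyl]-1,3-dithian-2-yl}-2-[4-(benzyloxy)-3,5-dimethoxybenzyl]-3-hydroxypropan-1-one
Conditions: LDA, THF, −78 °C; CH2O (g, from cracked paraformaldehyde), −78 °C; AcOH quench at −78 °C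
Reagents that add atoms: formaldehyde, C=O
Why: Aldol addition of the lithium enolate, formed at the only enolisable position of 12, to monomeric formaldehyde; the new centre is racemic and is meant to stay labile.

Step 10
Reactants: 13 rac-1-{2-[4-(benzyloxy)-3-methoxybenzyl]-1,3-dithian-2-yl}-2-[4-(benzyloxy)-3,5-dimethoxybenzyl]-3-hydroxypropan-1-one
Product: 14 rac-1-[4-(benzyloxy)-3-methoxyphenyl]-4-[4-(benzyloxy)-3,5-dimethoxybenzyl]-5-hydroxypentane-2,3-dione
Conditions: Hg(ClO4)2·3H2O, CaCO3, THF/H2O 5:1, 0 °C; filtered through Celite and used directly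
Reagents that add atoms: water, O
Why: Thiophilic Hg(II)-assisted hydrolysis of the S,S-ketal under carbonate buffer, which should be helped by the neighbouring hydroxyl trapping the thionium ion; benzyl ethers and arenes are not oxidised.

Step 11
Reactants: 14 rac-1-[4-(benzyloxy)-3-methoxyphenyl]-4-[4-(benzyloxy)-3,5-dimethoxybenzyl]-5-hydroxypentane-2,3-dione
Product: 16 (3S,4S)-3-[4-(benzyloxy)-3-methoxybenzyl]-4-[4-(benzyloxy)-3,5-dimethoxybenzyl]-3-hydroxyoxolan-2-one, via cyclic hemiketal 15 (not isolated)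
Conditions: Cu(OTf)2 (10 mol %), the appropriate enantiomer of t-Bu-box (11 mol %), i-Pr2NEt (20 mol %), 4 Å MS, CH2Cl2, −20 → 0 °C, Ar
Reagents that add atoms: none
Why: Proposed new method: the C5 hydroxyl of 14 adds to the distal C2 ketone (5-exo-trig, O1–C2 bond) to give hemiketal 15, whose hemiketal oxygen and C3 ketone chelate copper; loss of the hemiketal proton to the amine then drives a 1,2-shift of the 4-(benzyloxy)-3-methoxybenzyl group from C2 to C3 while C2 becomes the lactone carbonyl, a step made irreversible by the gain of ester resonance. The closest known reaction types are base- or Lewis-acid-promoted α-ketol and benzilic ester rearrangements and chiral-Lewis-acid-catalysed enantioselective α-ketol rearrangements of chelating α-hydroxy ketones; running such a shift on a ring–chain-equilibrating hemiketal as a dynamic kinetic asymmetric process is the untested part. The oxolane is the only ring formed and it closes in the hemiketalisation, not in the shift. The shift is suprafacial, so C3 takes its configuration from the hemiketal carbon, which the chiral copper complex has to select inside its own chelate ring ((2R)-15), whereas C4 is set by the substrate: the benzyl group should cross the ketone face anti to the C4 arylmethyl group, which leaves the new hydroxyl cis to that group. Since the hemiketal carbon epimerises by ring opening and C4 by copper/amine-mediated enolisation of the C3 ketone, all four stereoisomers of 15 should drain through the matched (2R,4S) isomer. The step needs the catalysed shift to outrun the uncatalysed one and the dehydration of 15, and regiochemistry is not in question because only the five-membered hemiketal can form and it carries a single carbon substituent able to migrate.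

Step 12
Reactants: 16 (3S,4S)-3-[4-(benzyloxy)-3-methoxybenzyl]-4-[4-(benzyloxy)-3,5-dimethoxybenzyl]-3-hydroxyoxolan-2-one
Product: 17 (3S,4S)-3-hydroxy-3-(4-hydroxy-3-methoxybenzyl)-4-(4-hydroxy-3,5-dimethoxybenzyl)oxolan-2-one
Conditions: H2 (1 atm), 10 % Pd/C, EtOAc/EtOH, rt
Reagents that add atoms: none
Why: Hydrogenolysis of the two aryl benzyl ethers under neutral conditions; the lactone, the tertiary alcohol, the quaternary C3 and the non-enolisable C4 are untouched.

**Compound list**

1 | vanillin (4-hydroxy-3-methoxybenzaldehyde) | COc1cc(C=O)ccc1O | starting material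
2 | 4-(benzyloxy)-3-methoxybenzaldehyde | COc1cc(C=O)ccc1OCc1ccccc1 | intermediate
3 | [4-(benzyloxy)-3-methoxyphenyl]methanol | COc1cc(CO)ccc1OCc1ccccc1 | intermediate
4 | 1-(benzyloxy)-4-(bromomethyl)-2-methoxybenzene | COc1cc(CBr)ccc1OCc1ccccc1 | intermediate
5 | 1,3-dithiane | C1CSCSC1 | starting material
6 | 2-[4-(benzyloxy)-3-methoxybenzyl]-1,3-dithiane | COc1cc(CC2SCCCS2)ccc1OCc1ccccc1 | intermediate
7 | syringaldehyde (4-hydroxy-3,5-dimethoxybenzaldehyde) | COc1cc(C=O)cc(OC)c1O | starting material
8 | 4-(benzyloxy)-3,5-dimethoxybenzaldehyde | COc1cc(C=O)cc(OC)c1OCc1ccccc1 | intermediate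
9 | diethyl {2-[methoxy(methyl)amino]-2-oxoethyl}phosphonate | CCOP(=O)(CC(=O)N(C)OC)OCC | starting material
10 | (2E)-3-[4-(benzyloxy)-3,5-dimethoxyphenyl]-N-methoxy-N-methylprop-2-enamide | COc1cc(/C=C/C(=O)N(C)OC)cc(OC)c1OCc1ccccc1 | intermediate
11 | 3-[4-(benzyloxy)-3,5-dimethoxyphenyl]-N-methoxy-N-methylpropanamide | COc1cc(CCC(=O)N(C)OC)cc(OC)c1OCc1ccccc1 | intermediate
12 | 1-{2-[4-(benzyloxy)-3-methoxybenzyl]-1,3-dithian-2-yl}-3-[4-(benzyloxy)-3,5-dimethoxyphenyl]propan-1-one | COc1cc(CC2(C(=O)CCc3cc(OC)c(OCc4ccccc4)c(OC)c3)SCCCS2)ccc1OCc1ccccc1 | intermediate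
13 | rac-1-{2-[4-(benzyloxy)-3-methoxybenzyl]-1,3-dithian-2-yl}-2-[4-(benzyloxy)-3,5-dimethoxybenzyl]-3-hydroxypropan-1-one | COc1cc(CC2(C(=O)C(CO)Cc3cc(OC)c(OCc4ccccc4)c(OC)c3)SCCCS2)ccc1OCc1ccccc1 | intermediate
14 | rac-1-[4-(benzyloxy)-3-methoxyphenyl]-4-[4-(benzyloxy)-3,5-dimethoxybenzyl]-5-hydroxypentane-2,3-dione (key-step precursor; equilibrates with its enol and with 15) | O=C(Cc1ccc(OCc2ccccc2)c(OC)c1)C(=O)C(CO)Cc1cc(OC)c(OCc2ccccc2)c(OC)c1 | intermediate
15 | (2R,4S)-2-[4-(benzyloxy)-3-methoxybenzyl]-4-[4-(benzyloxy)-3,5-dimethoxybenzyl]-2-hydroxyoxolan-3-one (catalyst-matched isomer of the equilibrating hemiketal; not isolated) | COc1cc(C[C@@]2(O)OC[C@H](Cc3cc(OC)c(OCc4ccccc4)c(OC)c3)C2=O)ccc1OCc1ccccc1 | intermediate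
16 | (3S,4S)-3-[4-(benzyloxy)-3-methoxybenzyl]-4-[4-(benzyloxy)-3,5-dimethoxybenzyl]-3-hydroxyoxolan-2-one | COc1cc(C[C@@]2(O)C(=O)OC[C@@H]2Cc2cc(OC)c(OCc3ccccc3)c(OC)c2)ccc1OCc1ccccc1 | intermediate
17 | (3S,4S)-3-hydroxy-3-(4-hydroxy-3-methoxybenzyl)-4-(4-hydroxy-3,5-dimethoxybenzyl)oxolan-2-one (CNP0315014.1) | COc1cc(C[C@@]2(O)C(=O)OC[C@@H]2Cc2cc(OC)c(O)c(OC)c2)ccc1O | target

**Step count and risks**

Total steps: 12. Longest linear sequence: 9 (steps 1–4 and 8–12); the syringyl arm (steps 5–7) joins at step 8.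

Steps most likely to fail:

1. Step 11 (proposed new method).
   - What may go wrong: an uncatalysed or achiral-Lewis-acid shift may compete and erode enantioselection; C4 may epimerise too slowly, so that only a kinetic resolution results; the hemiketal may dehydrate or lose its ring oxygen by β-elimination instead of rearranging; facial control of the migration relative to the C4 group may be poor.
   - Fallback by known chemistry: it sets out from aldehyde 8 and comes back at 16.
   - Stobbe condensation of 8 with dimethyl succinate (KOt-Bu, t-BuOH, reflux) should give (3E)-4-[4-(benzyloxy)-3,5-dimethoxyphenyl]-3-(methoxycarbonyl)but-3-enoic acid F1.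
   - Asymmetric hydrogenation with a cationic Rh(I)–chiral bisphosphine catalyst (H2, MeOH, Et3N), which leaves aryl benzyl ethers alone, should give (3R)-4-[4-(benzyloxy)-3,5-dimethoxyphenyl]-3-(methoxycarbonyl)butanoic acid F2.
   - Reduction of the ester in the potassium carboxylate with Ca(BH4)2 (CaCl2, NaBH4, EtOH) and acidification should close (4R)-4-[4-(benzyloxy)-3,5-dimethoxybenzyl]oxolan-2-one F3.
   - Enolate hydroxylation (KHMDS, 2-(phenylsulfonyl)-3-phenyloxaziridine, THF, −78 °C) should give (3R,4S)-4-[4-(benzyloxy)-3,5-dimethoxybenzyl]-3-hydroxyoxolan-2-one F4, whose C3 configuration is of no consequence.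
   - The dianion of F4 (LiHMDS, 2.2 equiv, THF/HMPA, −78 → −30 °C) is alkylated with bromide 4 on the face anti to the C4 substituent, the established entry to trans-3,4-dibenzyl-3-hydroxy lactones, to give 16.

2. Step 10.
   - What may go wrong: the deactivated 2-acyl dithiane may cleave slowly, and the liberated β-hydroxy diketone may meanwhile suffer Lewis-acid- or carbonate-promoted β-elimination of the hydroxyl, dehydration of the hemiketal, or a premature uncatalysed shift to racemic lactone.
   - Fallback: it sets out from 13 and comes back at 14.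
   - Silylation (TBSCl, imidazole, DMF) gives rac-1-{2-[4-(benzyloxy)-3-methoxybenzyl]-1,3-dithian-2-yl}-2-[4-(benzyloxy)-3,5-dimethoxybenzyl]-3-[(tert-butyldimethylsilyl)oxy]propan-1-one F5.
   - Non-oxidative, metal-free S-methylation/hydrolysis (MeI, CaCO3, MeCN/H2O, 45 °C) gives rac-1-[4-(benzyloxy)-3-methoxyphenyl]-4-[4-(benzyloxy)-3,5-dimethoxybenzyl]-5-[(tert-butyldimethylsilyl)oxy]pentane-2,3-dione F6, which cannot cyclise or rearrange and can be purified.
   - Desilylation with HF·pyridine (THF, 0 °C) releases 14 immediately before step 11.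

3. Step 8.
   - What may go wrong: the hindered tertiary carbanion may act as a base (enolisation of the amide, metalation next to the benzyl ether oxygen) faster than it adds to the amide carbonyl.
   - Fallback: it sets out from amide 11 (with dithiane 6) and comes back at 12.
   - Reduction of 11 with DIBAL-H (THF, −78 °C) gives 3-[4-(benzyloxy)-3,5-dimethoxyphenyl]propanal F7.
   - Addition of lithiated 6 to this far more reactive electrophile (THF, −78 °C) gives rac-1-{2-[4-(benzyloxy)-3-methoxybenzyl]-1,3-dithian-2-yl}-3-[4-(benzyloxy)-3,5-dimethoxyphenyl]propan-1-ol F8.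
   - Parikh–Doering oxidation (SO3·pyridine, DMSO, i-Pr2NEt, CH2Cl2, 0 °C) gives 12.

**Further compounds**

F1 | step 11 | (3E)-4-[4-(benzyloxy)-3,5-dimethoxyphenyl]-3-(methoxycarbonyl)but-3-enoic acid | COC(=O)/C(=C/c1cc(OC)c(OCc2ccccc2)c(OC)c1)CC(=O)O
F2 | step 11 | (3R)-4-[4-(benzyloxy)-3,5-dimethoxyphenyl]-3-(methoxycarbonyl)butanoic acid | COC(=O)[C@H](Cc1cc(OC)c(OCc2ccccc2)c(OC)c1)CC(=O)O
F3 | step 11 | (4R)-4-[4-(benzyloxy)-3,5-dimethoxybenzyl]oxolan-2-one | O=C1C[C@@H](Cc2cc(OC)c(OCc3ccccc3)c(OC)c2)CO1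
F4 | step 11 | (3R,4S)-4-[4-(benzyloxy)-3,5-dimethoxybenzyl]-3-hydroxyoxolan-2-one | O[C@H]1C(=O)OC[C@@H]1Cc1cc(OC)c(OCc2ccccc2)c(OC)c1
F5 | step 10 | rac-1-{2-[4-(benzyloxy)-3-methoxybenzyl]-1,3-dithian-2-yl}-2-[4-(benzyloxy)-3,5-dimethoxybenzyl]-3-[(tert-butyldimethylsilyl)oxy]propan-1-one | COc1cc(CC2(C(=O)C(CO[Si](C)(C)C(C)(C)C)Cc3cc(OC)c(OCc4ccccc4)c(OC)c3)SCCCS2)ccc1OCc1ccccc1
F6 | step 10 | rac-1-[4-(benzyloxy)-3-methoxyphenyl]-4-[4-(benzyloxy)-3,5-dimethoxybenzyl]-5-[(tert-butyldimethylsilyl)oxy]pentane-2,3-dione | O=C(Cc1ccc(OCc2ccccc2)c(OC)c1)C(=O)C(CO[Si](C)(C)C(C)(C)C)Cc1cc(OC)c(OCc2ccccc2)c(OC)c1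
F7 | step 8 | 3-[4-(benzyloxy)-3,5-dimethoxyphenyl]propanal | COc1cc(CCC=O)cc(OC)c1OCc1ccccc1
F8 | step 8 | rac-1-{2-[4-(benzyloxy)-3-methoxybenzyl]-1,3-dithian-2-yl}-3-[4-(benzyloxy)-3,5-dimethoxyphenyl]propan-1-ol | COc1cc(CC2(C(O)CCc3cc(OC)c(OCc4ccccc4)c(OC)c3)SCCCS2)ccc1OCc1ccccc1
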